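**Retrosynthetic overview**
- The target is reached last from its 2,4-bis(benzyl) ether by hydrogenolysis of the two ArO–Bn bonds.
- The heptan-3-one chain is cut on both sides of the carbonyl carbon C3 (bonds C2–C3 and C3–C4). C3 lies between the two-carbon arm C1–C2 on the 2,4-dioxygenated 3-methoxyphenyl ring and the four-carbon arm C4–C7 on the 4-methoxyphenyl ring, so C3 can be brought in as carbon monoxide between a 2-arylethyl iodide and a B-(4-arylbutyl)-9-BBN.
- Iodide ⇐ 2-arylethanol ⇐ styrene ⇐ benzaldehyde ⇐ 1,3-bis(benzyloxy)-2-methoxybenzene ⇐ 2-methoxyresorcinol.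
- Borane ⇐ 4-(4-methoxyphenyl)but-1-ene + 9-BBN ⇐ 4-methoxybenzyl chloride + allylmagnesium bromide.
- No ring is formed: both benzene rings are bought and only the C7 chain between them is built.

Key step: step 8

Assumption: the target has no stereocentre, no stereogenic double bond and no axis, so it is achiral; "single enantiomer" is taken to mean the constitution shown, and no step needs stereocontrol.

**Step 1**
Reactants: 1 2-methoxyresorcinol (2-methoxybenzene-1,3-diol)
Product: 2 1,3-bis(benzyloxy)-2-methoxybenzene
Conditions: BnBr (2.3 equiv), K2CO3, DMF, rt → 60 °C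
Reagents that add atoms: benzyl bromide, BrCc1ccccc1
Why: Williamson ether synthesis, in which carbonate deprotonates both phenols and each phenoxide displaces bromide from benzyl bromide by SN2, so both oxygens carry a group that the last step removes without touching the methyl ethers.

**Step 2**
Reactants: 2 1,3-bis(benzyloxy)-2-methoxybenzene
Product: 4 2,4-bis(benzyloxy)-3-methoxybenzaldehyde, via aryl iminium chloride 3 (not isolated)
Conditions: POCl3, DMF, 0 → 70 °C; then aq NaOAc, rt
Reagents that add atoms: N,N-dimethylformamide, CN(C)C=O; water, O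
Why: Vilsmeier–Haack formylation, in which the chloroiminium ion should attack C4 (equivalent to C6; para to one benzyloxy group and ortho to the other) rather than C5 (meta to both and para only to the flanked, twisted methoxy group), and aqueous acetate hydrolyses iminium 3 to the aldehyde.

**Step 3**
Reactants: 4 2,4-bis(benzyloxy)-3-methoxybenzaldehyde
Product: 5 1,3-bis(benzyloxy)-4-ethenyl-2-methoxybenzene
Conditions: Ph3PCH3Br, KOtBu, THF, 0 °C → rt
Reagents that add atoms: methyltriphenylphosphonium bromide, C[P+](c1ccccc1)(c1ccccc1)c1ccccc1.[Br-]
Why: Wittig methylenation of a non-enolisable aryl aldehyde with the unstabilised ylide, which gives a terminal vinyl group with no alkene geometry to control.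

**Step 4**
Reactants: 5 1,3-bis(benzyloxy)-4-ethenyl-2-methoxybenzene
Product: 7 2-[2,4-bis(benzyloxy)-3-methoxyphenyl]ethan-1-ol, via B-(2-arylethyl)-9-BBN 6 (not isolated)
Conditions: 9-BBN, THF, 0 °C → rt; then 3 M NaOH, 30% H2O2, 0 °C → rt
Reagents that add atoms: 9-borabicyclo[3.3.1]nonane, B1C2CCCC1CCC2 (atoms of intermediate 6); hydrogen peroxide, OO
Why: Hydroboration–oxidation, in which the bulky 9-BBN should place boron on the terminal carbon of the styrene (anti-Markovnikov) and alkaline peroxide replaces boron by OH while the benzyl ethers are untouched.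

**Step 5**
Reactants: 7 2-[2,4-bis(benzyloxy)-3-methoxyphenyl]ethan-1-ol
Product: 8 1,3-bis(benzyloxy)-4-(2-iodoethyl)-2-methoxybenzene
Conditions: I2, PPh3, imidazole, CH2Cl2, 0 °C → rt
Reagents that add atoms: iodine, II
Why: Appel-type iodination, in which the alcohol is activated as its alkoxyphosphonium ion and displaced by iodide in an SN2 step at a primary carbon under near-neutral conditions that should not cause elimination to the styrene.

**Step 6**
Reactants: 9 4-methoxybenzyl chloride; 10 allylmagnesium bromide
Product: 11 1-(but-3-en-1-yl)-4-methoxybenzene (4-(4-methoxyphenyl)but-1-ene)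
Conditions: THF/Et2O, 0 °C → rt, slow addition of 9 to 10
Reagents that add atoms: none
Why: Direct substitution of a reactive benzylic chloride by an allylic Grignard reagent, a standard way to 4-arylbut-1-enes, with inverse addition to limit benzylic homocoupling.

**Step 7**
Reactants: 11 1-(but-3-en-1-yl)-4-methoxybenzene
Product: 12 9-[4-(4-methoxyphenyl)butyl]-9-borabicyclo[3.3.1]nonane (air-sensitive; kept under argon)
Conditions: 9-BBN (0.5 M in THF), 0 °C → rt; THF evaporated under Ar, residue taken up in benzene
Reagents that add atoms: 9-borabicyclo[3.3.1]nonane, B1C2CCCC1CCC2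
Why: Hydroboration of a monosubstituted alkene with 9-BBN should put boron on the terminal carbon with essentially complete regioselectivity, and the B-alkyl-9-BBN formed transfers only its primary alkyl group in the coupling that follows.

**Step 8**
Reactants: 8 1,3-bis(benzyloxy)-4-(2-iodoethyl)-2-methoxybenzene; 12 9-[4-(4-methoxyphenyl)butyl]-9-borabicyclo[3.3.1]nonane; 13 carbon monoxide
Product: 14 1-[2,4-bis(benzyloxy)-3-methoxyphenyl]-7-(4-methoxyphenyl)heptan-3-one
Conditions: Pd(PPh3)4 (5 mol %), K3PO4 (3 equiv), CO (1 atm, raised to 10–20 atm if needed), benzene, hν (visible lamp), rt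
Reagents that add atoms: none
Why: Photoexcited Pd(0) should transfer an electron to the primary C–I bond of 8 to give the 2-arylethyl radical and Pd(I)–I, and the radical adds CO to form an acyl radical that recombines with palladium to the acylpalladium(II) iodide. Phosphate converts borane 12 into a borate that transfers its primary 4-arylbutyl group (the bicyclic B–C bonds of 9-BBN do not migrate), and reductive elimination forms the C3–C4 bond after the C2–C3 bond, so the carbon of CO becomes C3. The closest known reaction type is the light-assisted, palladium-catalysed carbonylative Suzuki–Miyaura coupling of iodoalkanes with 9-alkyl-9-BBN reagents to dialkyl ketones, applied here directly to two unhindered primary partners. No ring is closed and no stereocentre is formed. The step needs chemoselectivity for the three-component ketone over direct alkyl–alkyl coupling, over β-hydride loss to styrene 5 and over hydrogen transfer from the ortho benzyloxy CH2 to the radical; CO pressure favours acyl formation over the first two, and the last is a slow 1,6-shift through a seven-membered transition state. The position of the ketone is fixed by placing iodine on the two-carbon fragment and boron on the four-carbon fragment, and the aryl methyl and benzyl ethers are inert to the conditions.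

**Step 9**
Reactants: 14 1-[2,4-bis(benzyloxy)-3-methoxyphenyl]-7-(4-methoxyphenyl)heptan-3-one
Product: 15 1-(2,4-dihydroxy-3-methoxyphenyl)-7-(4-methoxyphenyl)heptan-3-one (target, achiral)
Conditions: H2 (1 atm), 10% Pd/C, EtOAc, rt
Reagents that add atoms: none
Why: Catalytic hydrogenolysis should cleave only the two benzylic C–O bonds while the non-benzylic C3 ketone and the aryl methyl ethers stay, and the neutral aprotic solvent keeps the freed ortho phenol from forming a ketal or chromene with the ketone.

**Compound list**
1 | 2-methoxyresorcinol (2-methoxybenzene-1,3-diol) | COc1c(O)cccc1O | starting material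
2 | 1,3-bis(benzyloxy)-2-methoxybenzene | COc1c(OCc2ccccc2)cccc1OCc1ccccc1 | intermediate
3 | N-[2,4-bis(benzyloxy)-3-methoxybenzylidene]-N-methylmethanaminium chloride (aryl iminium chloride) | C[N+](C)=Cc1ccc(OCc2ccccc2)c(OC)c1OCc1ccccc1.[Cl-] | intermediate
4 | 2,4-bis(benzyloxy)-3-methoxybenzaldehyde | COc1c(OCc2ccccc2)ccc(C=O)c1OCc1ccccc1 | intermediate
5 | 1,3-bis(benzyloxy)-4-ethenyl-2-methoxybenzene | COc1c(OCc2ccccc2)ccc(C=C)c1OCc1ccccc1 | intermediate
6 | 9-{2-[2,4-bis(benzyloxy)-3-methoxyphenyl]ethyl}-9-borabicyclo[3.3.1]nonane | COc1c(OCc2ccccc2)ccc(CCB2C3CCCC2CCC3)c1OCc1ccccc1 | intermediate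
7 | 2-[2,4-bis(benzyloxy)-3-methoxyphenyl]ethan-1-ol | COc1c(OCc2ccccc2)ccc(CCO)c1OCc1ccccc1 | intermediate
8 | 1,3-bis(benzyloxy)-4-(2-iodoethyl)-2-methoxybenzene | COc1c(OCc2ccccc2)ccc(CCI)c1OCc1ccccc1 | intermediate
9 | 4-methoxybenzyl chloride | COc1ccc(CCl)cc1 | starting material
10 | allylmagnesium bromide | C=CC[Mg]Br | starting material
11 | 1-(but-3-en-1-yl)-4-methoxybenzene | C=CCCc1ccc(OC)cc1 | intermediate
12 | 9-[4-(4-methoxyphenyl)butyl]-9-borabicyclo[3.3.1]nonane | COc1ccc(CCCCB2C3CCCC2CCC3)cc1 | intermediate
13 | carbon monoxide | [C-]#[O+] | starting material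
14 | 1-[2,4-bis(benzyloxy)-3-methoxyphenyl]-7-(4-methoxyphenyl)heptan-3-one | COc1ccc(CCCCC(=O)CCc2ccc(OCc3ccccc3)c(OC)c2OCc2ccccc2)cc1 | intermediate
15 | 1-(2,4-dihydroxy-3-methoxyphenyl)-7-(4-methoxyphenyl)heptan-3-one | COc1ccc(CCCCC(=O)CCc2ccc(O)c(OC)c2O)cc1 | target

**Step count**
Total steps: 9. Longest linear sequence: 7 (steps 1, 2, 3, 4, 5, 8, 9); the borane branch (steps 6, 7) joins at step 8.

**Steps most likely to fail**

Step 8 (carbonylative coupling). CO capture by the 2-arylethyl radical or by palladium may be too slow. The iodide would then be consumed by direct alkyl–alkyl coupling, β-hydride elimination, reduction, or hydrogen transfer from the ortho benzyloxy group. The fallback is a two-component acylation that uses neither CO nor radicals. It sets out from iodide 8: insertion of activated zinc dust (LiCl, THF, 25–40 °C) should give [2-(2,4-bis(benzyloxy)-3-methoxyphenyl)ethyl]zinc iodide F1. Purchased 5-(4-methoxyphenyl)pentanoic acid (COc1ccc(CCCCC(=O)O)cc1) is converted with oxalyl chloride and catalytic DMF in CH2Cl2 into 5-(4-methoxyphenyl)pentanoyl chloride F2. Negishi acylation of F2 with F1 (Pd(PPh3)4 cat., THF, 0 °C → rt) should form the C2–C3 bond and comes back to the route at ketone 14.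

Step 2 (formylation). The trialkoxyarene may convert incompletely, or a benzyl ether may be lost to acid at the temperature the Vilsmeier reaction needs. The fallback sets out from 2: bromination with NBS in MeCN (0 °C → rt) should give 1,3-bis(benzyloxy)-4-bromo-2-methoxybenzene F3, by the same para-to-benzyloxy preference. Suzuki–Miyaura vinylation of F3 (potassium vinyltrifluoroborate, PdCl2(dppf), Cs2CO3, THF/H2O, 80 °C) should give the styrene directly. It comes back to the route at 5 and bypasses aldehyde 4 and the Wittig step.

Step 9 (debenzylation). Hydrogenation may run on to reduce the ketone, or the freed ortho phenol may close onto the ketone on the catalyst to give chroman-type products. The fallback is a non-reductive Lewis-acid debenzylation with a cation scavenger. It sets out from 14: BCl3 and pentamethylbenzene in CH2Cl2 at −78 °C, quenched cold with MeOH, should cleave the benzyl ethers selectively over the methyl ethers. It arrives at target 15 and makes no new compound (F0).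

**Further compounds**
F1 | step 8 | [2-(2,4-bis(benzyloxy)-3-methoxyphenyl)ethyl]zinc iodide | COc1c(OCc2ccccc2)ccc(CC[Zn]I)c1OCc1ccccc1
F2 | step 8 | 5-(4-methoxyphenyl)pentanoyl chloride | COc1ccc(CCCCC(=O)Cl)cc1
F3 | step 2 | 1,3-bis(benzyloxy)-4-bromo-2-methoxybenzene | COc1c(OCc2ccccc2)ccc(Br)c1OCc1ccccc1
F0 | step 9 | none | none
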